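Over 40 min a row of flasks was to run, with the substrate charge raised from one to the next and the reagent, initiator and radical scavenger held, and I had to say how much target stood at the end.

| setting | Tuesday's | Saturday's | elm | alder | birch | oak |
|---|---|---|---|---|---|---|
| substrate | 0.31 M | 0.86 M | 0.30 M | 0.60 M | 1.2 M | 2.5 M |
| reagent | 0.45 M | 0.45 M | 0.450 M | 0.450 M | 0.450 M | 0.450 M |
| initiator | 15 mM | 15 mM | 15 mM | 15 mM | 15 mM | 15 mM |
| radical scavenger | 0.18 mM | 0.18 mM | 0.18 mM | 0.18 mM | 0.18 mM | 0.18 mM |
| remark | run made earlier | run made earlier |  |  |  |  |
| time |  |  | 40 min | 40 min | 40 min | 40 min |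

| run | time / min | target / % | substrate / % |
|---|---|---|---|
| Tuesday's | 8.00 | 5.9 | 92.5 |
| Tuesday's | 15.0 | 10.0 | 86.6 |
| Tuesday's | 20.0 | 12.4 | 84.1 |
| Tuesday's | 30.0 | 16.6 | 75.6 |
| Saturday's | 8.00 | 6.2 | 92.5 |
| Saturday's | 15.0 | 9.7 | 84.9 |
| Saturday's | 20.0 | 10.2 | 80.6 |
| Saturday's | 30.0 | 10.3 | 70.7 |

(scatter of a reading: 0.5 percentage points)

- [target] at the end for elm, alder, birch, oak, in this order
- how that number moves from the first to the last of them (rises, then falls / rises all the way / hardly changes / falls, then rises / falls all the way)

- "hardly changes" means that all values lie within two and a half points (for a concentration: within two and a half percent of the largest)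

At the first reading the two earlier runs had turned nearly the same share of very different charges into target, 5.9 % and 6.2 %. So I took making as first order in substrate, with a making constant of about 0.00756 min⁻¹. What slowed it showed on Saturday: target stalled while substrate kept falling, and the balance opened. I read the gap as target eaten by substrate, each event removing two units from the balance. Dividing the final gap by twice the charge and by the running sum of substrate times target gave 0.0580 M⁻¹ min⁻¹ for Saturday and 0.0538 M⁻¹ min⁻¹ for Tuesday, mean 0.0559 M⁻¹ min⁻¹.

At a given substrate, eating is then pseudo-first-order in target, and on this reading substrate multiplies both rates, so it cancels from their balance. The ceiling, the target concentration at which eating equals making, is the making constant over the eating constant: 0.135 M. At Saturday's last reading substrate stood at 70.7 % and I reckoned that eating took 65.5 % of the making, which put the rise at about a quarter of its starting rate.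

In this reckoning, with the reagent held, more substrate nears the ceiling sooner. At charged substrate I reckoned 0.0661 M, 0.0999 M and 0.126 M for elm, alder and birch. Assuming one reagent per target made, oak would use up its reagent, the limiting reagent, in 23.8 min. Eating alone, starting from the ceiling at charged substrate, would then leave about 0.0141 M, so I expected the row to rise, then fall.

The forecast gave 0.062 M, 0.087 M, 0.088 M and 0.088 M, so that the row rises all the way, reading Saturday's stall thus: “Something finite has run out, probably the reagent, at about 5 reagent per target”.

The flasks gave 0.0576 M, 0.0896 M, 0.118 M and 0.0440 M: the row rises, then falls.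

    initiator → 2 initiating radical (k = 0.0213 min⁻¹)
    substrate + initiating radical ⇌ chain carrier (K = 24600 M⁻¹, k = 5460 M⁻¹ min⁻¹)
    reagent + chain carrier → target + initiating radical (k = 46900 M⁻¹ min⁻¹)
    2 initiating radical → ended chains A (k = 1.90 × 10⁶ M⁻¹ s⁻¹)
    radical scavenger + initiating radical → ended chains B (k = 5.69 × 10⁵ M⁻¹ s⁻¹)
    substrate + target → side product (k = 0.0517 M⁻¹ min⁻¹)

In elm at 16.3 min, target was being made 4.46 times faster than it was used up, and elm ended at 42.7 % of the ceiling I had read. Birch ended at 87.4 % of that ceiling, with 36 % of its reagent left, while oak ended with 0 % of its reagent and 0.0440 M of target.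

All runs stem from a simulated flask for an exercise, and the scatter is random.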